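The plan hinges on forming the C2–C1' bond as the last skeletal bond. C2, the fully substituted carbon of the pyran ring (ring B), is bound to O1, C3, the 2-methyl group and C1'. Such an O-bound quaternary carbon arises when a carbon nucleophile attacks C2 of a 2-methylbenzopyrylium cation. The chain C1'–C13', with C4' and C8' already in place, is therefore brought in as a terminal alkyne. One ligand-controlled, copper-catalysed alkynylation unites both halves and fixes the configuration at C2. Its precursors are 2,8-dimethyl-4-oxo-4H-chromen-6-yl pivalate (rings A and B complete) and (4R,8S)-4,8,12-trimethyltridec-11-en-1-yne; two reductions then complete the target.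

Key step: step 8

Remarks and assumptions
- Assumption: the facial preference of a P,N ligand on a 2-methylbenzopyrylium ion cannot be predicted with confidence; (S)-StackPhos is written, and its enantiomer is to be used if a trial shows the opposite sense (C4' and C8' are too remote to interfere).
- Stereochemical mapping: for 4'R the methyl-bearing C4 unit must be joined to C6' through the carbon that is CH2Br in (S)-3-bromo-2-methylpropan-1-ol. Coupling a citronellyl Grignard reagent at the tosyloxymethyl carbon of the (S)-Roche ester would give the 4'-epimer and risks elimination to methacrylate, so the commercial bromo alcohol is used.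
- Descriptors: C8' is S by the CIP rules in the 11'-ene, although its spatial arrangement is that of 8'R in saturated tocopherols. C2 is S in alkyne 20 and R once C1' is sp3, with no change in space.
- Precursor design: chromone 8 is converted fully into cation 17 before base or copper is present. The C6 pivalate is inert to TBSOTf, sits para to O1 and so makes the cation more electrophilic, and is cleaved by the last reduction without a separate step. Ketone 20 and ketone 21 are kept away from base, because 2,2-disubstituted chroman-4-ones can epimerise at C2 by retro-oxa-Michael ring opening.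

Step 1
Reactants: 1 4-methoxy-2-methylphenol
Product: 4 1-(2-hydroxy-5-methoxy-3-methylphenyl)ethan-1-one, via aryl acetate 2 (not isolated), via difluoroboron chelate 3 (not isolated)
Conditions: Ac2O (1.2 equiv), BF3·OEt2 (3 equiv), 90 °C; then H2O, MeOH, 60 °C
Reagents that add atoms: acetic anhydride CC(=O)OC(C)=O
Why: O-Acetylation and BF3-promoted Fries rearrangement should deliver the acetyl group to C6 of the phenol, the only open position ortho to the phenolic oxygen, because the O,O-difluoroboron chelate 3 is the thermodynamic sink, and warm aqueous methanol then hydrolyses the chelate.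

Step 2
Reactants: 4 1-(2-hydroxy-5-methoxy-3-methylphenyl)ethan-1-one
Product: 7 6-hydroxy-2,8-dimethyl-4H-chromen-4-one, via 1,3-diketone 5 (not isolated), via 6-methoxychromone 6 (not isolated)
Conditions: NaH (4 equiv), EtOAc, PhMe, 80 °C; evaporate; 48% aq. HBr, AcOH, 110 °C
Reagents that add atoms: ethyl acetate CCOC(C)=O
Why: Claisen condensation of the ketone enolate with ethyl acetate gives diketone 5, and hot HBr/AcOH then effects both cyclodehydration to the 2-methylchromone (ring B) and SN2 demethylation of the protonated aryl methyl ether by bromide, both tolerated by a chromone that carries no acid-sensitive group.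

Step 3
Reactants: 7 6-hydroxy-2,8-dimethyl-4H-chromen-4-one
Product: 8 2,8-dimethyl-4-oxo-4H-chromen-6-yl pivalate (fragment 1)
Conditions: PivCl, Et3N, DMAP (cat.), CH2Cl2, 0 °C to rt
Reagents that add atoms: pivaloyl chloride CC(C)(C)C(Cl)=O
Why: DMAP-catalysed O-acylation of the unhindered C6 phenol installs an ester that withstands TBSOTf, withdraws electron density from O1 in the later cation and is removed by the final hydride step.

Step 4
Reactants: 9 (R)-citronellol
Product: 10 (R)-8-bromo-2,6-dimethyloct-2-ene
Conditions: CBr4, PPh3, CH2Cl2, 0 °C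
Reagents that add atoms: carbon tetrabromide BrC(Br)(Br)Br
Why: Appel reaction (SN2 displacement of the alkoxyphosphonium ion by bromide at C1) leaves the remote stereocentre and the trisubstituted alkene untouched.

Step 5
Reactants: 10 (R)-8-bromo-2,6-dimethyloct-2-ene; 11 (S)-3-bromo-2-methylpropan-1-ol
Product: 14 (2R,6S)-2,6,10-trimethylundec-9-en-1-ol, via citronellylmagnesium bromide 12 (not isolated), via bromomagnesium alkoxide 13 (not isolated)
Conditions: Mg, THF, 40 °C (10 to 12); MeMgBr (1.0 equiv), THF, −20 °C (11 to 13); then 12 (1.3 equiv), Li2CuCl4 (3 mol%), THF, −20 °C to rt; 1 M aq. HCl, 0 °C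
Reagents that add atoms: none
Why: Copper-catalysed sp3–sp3 Grignard cross-coupling (Kochi coupling) at the primary C–Br bond of 13, whose hydroxyl group is masked in the flask as its magnesium alkoxide, forms bonds only at CH2 carbons, so the citronellyl centre (C8') and the methyl-bearing centre (C4') are carried over unchanged, CH2Br becoming C5' and CH2OH remaining as C3'.

Step 6
Reactants: 14 (2R,6S)-2,6,10-trimethylundec-9-en-1-ol
Product: 15 (2R,6S)-2,6,10-trimethylundec-9-en-1-yl 4-methylbenzenesulfonate
Conditions: TsCl, Et3N, DMAP (cat.), CH2Cl2, 0 °C to rt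
Reagents that add atoms: 4-methylbenzenesulfonyl chloride Cc1ccc(cc1)S(Cl)(=O)=O
Why: Sulfonylation of the primary alcohol (tosylation) activates C3' for substitution without touching C4'.

Step 7
Reactants: 15 (2R,6S)-2,6,10-trimethylundec-9-en-1-yl 4-methylbenzenesulfonate
Product: 16 (4R,8S)-4,8,12-trimethyltridec-11-en-1-yne (fragment 2)
Conditions: LiC≡CH·H2NCH2CH2NH2 (3 equiv), DMSO, rt
Reagents that add atoms: lithium acetylide–ethylenediamine complex [Li+].[C-]#C.NCCN
Why: SN2 alkylation of lithium acetylide in a dipolar aprotic solvent adds C2' and C1' at the CH2 of the β-branched primary tosylate, where a tosylate keeps E2 loss low, and C4' is not involved.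

Step 8
Reactants: 8 2,8-dimethyl-4-oxo-4H-chromen-6-yl pivalate (fragment 1); 16 (4R,8S)-4,8,12-trimethyltridec-11-en-1-yne (fragment 2)
Product: 20 (2S)-2,8-dimethyl-4-oxo-2-[(4R,8S)-4,8,12-trimethyltridec-11-en-1-yn-1-yl]chroman-6-yl pivalate, via benzopyrylium triflate 17 (not isolated), via copper acetylide 18 (not isolated), via silyl enol ether 19 (not isolated)
Conditions: TBSOTf (1.1 equiv), CH2Cl2, rt to 40 °C; then 16 (1.3 equiv), CuI (10 mol%), (S)-StackPhos (12 mol%), PhMe, −40 °C, i-Pr2NEt (1.5 equiv) added slowly; then 1 M aq. HCl, THF, 0 °C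
Reagents that add atoms: none
Why: Proposed new method: O-silylation of the C4 carbonyl of 8 by TBSOTf gives the aromatic 4-silyloxy-2-methylbenzopyrylium triflate 17, while i-Pr2NEt and ligated CuI turn 16 into the monovalent copper acetylide 18, which adds irreversibly to C2 to give silyl enol ether 19, hydrolysed to ketone 20 by dilute acid. The closest known reaction type is the CuI/chiral-ligand alkynylation of chromones that carry hydrogen or an ester group at C2 through the same silyloxybenzopyrylium ions; the extension proposed is to a 2-alkyl cation and thus to a non-activated, fully substituted C2. No ring is closed: a single C–C bond (C2–C1') joins two complete fragments. The new stereocentre C2 is set by the chiral pocket of the P,N-ligated copper acetylide, which blocks one face of the planar cation (reagent control), giving 2S in 20. Site selectivity for C2 over C4 should be secured in the substrate by the bulky silyloxy group at C4 and by the slender sp nucleophile, and the C6 pivalate para to O1 raises the electrophilicity of the cation. The competing process is deprotonation of the C2 methyl group to a 2-methylene-2H-chromene; it is reversible through the ammonium triflate whereas C–C bond formation is not, and slow addition of the amine at low temperature keeps the free base scarce.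

Step 9
Reactants: 20 (2S)-2,8-dimethyl-4-oxo-2-[(4R,8S)-4,8,12-trimethyltridec-11-en-1-yn-1-yl]chroman-6-yl pivalate
Product: 21 (2R)-2,8-dimethyl-4-oxo-2-[(4R,8S)-4,8,12-trimethyltridec-11-en-1-yl]chroman-6-yl pivalate
Conditions: H2 (1 atm), RhCl(PPh3)3 (10 mol%), PhMe/EtOH 1:1, rt, stopped when the alkyne and the cis-alkene are consumed
Reagents that add atoms: none
Why: Homogeneous hydrogenation with RhCl(PPh3)3 should saturate the C1'≡C2' alkyne through its cis-alkene much faster than it touches the trisubstituted C11'=C12' alkene and leaves the aryl ketone and the pivalate intact under neutral conditions, C2 becoming R only through the change in CIP priorities.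

Step 10
Reactants: 21 (2R)-2,8-dimethyl-4-oxo-2-[(4R,8S)-4,8,12-trimethyltridec-11-en-1-yl]chroman-6-yl pivalate
Product: 22 (2R)-2,8-dimethyl-2-[(4R,8S)-4,8,12-trimethyltridec-11-en-1-yl]chroman-6-ol
Conditions: LiAlH4 (4 equiv), AlCl3 (4 equiv), Et2O, 0 °C to reflux; 1 M aq. HCl, 0 °C
Reagents that add atoms: none
Why: Mixed-hydride (chloroalane) deoxygenation of an aryl ketone: hydride cleaves the pivalate and reduces C4=O to an aluminium alkoxide, the Lewis acid ionises it to a benzylic cation stabilised by O1, and a second hydride captures the cation, so C4 becomes CH2 and O6 is freed in one operation while the isolated alkene and the C2–O1 bond are not attacked.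

Compound list
1 | 4-methoxy-2-methylphenol | COc1ccc(O)c(C)c1 | starting material
2 | 4-methoxy-2-methylphenyl acetate | COc1ccc(OC(C)=O)c(C)c1 | intermediate (not isolated)
3 | O,O-difluoroboron chelate of 4 (2,2-difluoro-6-methoxy-4,8-dimethyl-1,3,2-benzodioxaborinine, zwitterionic form) | COc1cc(C)c2O[B-](F)(F)[O+]=C(C)c2c1 | intermediate (not isolated)
4 | 1-(2-hydroxy-5-methoxy-3-methylphenyl)ethan-1-one | COc1cc(C)c(O)c(C(C)=O)c1 | intermediate
5 | 1-(2-hydroxy-5-methoxy-3-methylphenyl)butane-1,3-dione | COc1cc(C)c(O)c(C(=O)CC(C)=O)c1 | intermediate (not isolated)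
6 | 6-methoxy-2,8-dimethyl-4H-chromen-4-one | COc1cc(C)c2oc(C)cc(=O)c2c1 | intermediate (not isolated)
7 | 6-hydroxy-2,8-dimethyl-4H-chromen-4-one | Cc1cc(=O)c2cc(O)cc(C)c2o1 | intermediate
8 | 2,8-dimethyl-4-oxo-4H-chromen-6-yl pivalate (fragment 1) | Cc1cc(=O)c2cc(OC(=O)C(C)(C)C)cc(C)c2o1 | intermediate
9 | (R)-citronellol, (3R)-3,7-dimethyloct-6-en-1-ol | CC(C)=CCC[C@@H](C)CCO | starting material
10 | (R)-8-bromo-2,6-dimethyloct-2-ene | CC(C)=CCC[C@@H](C)CCBr | intermediate
11 | (S)-3-bromo-2-methylpropan-1-ol | BrC[C@@H](C)CO | starting material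
12 | [(3R)-3,7-dimethyloct-6-en-1-yl]magnesium bromide | CC(C)=CCC[C@@H](C)CC[Mg]Br | intermediate (not isolated)
13 | bromomagnesium (S)-3-bromo-2-methylpropan-1-olate | BrC[C@@H](C)CO[Mg]Br | intermediate (not isolated)
14 | (2R,6S)-2,6,10-trimethylundec-9-en-1-ol | CC(C)=CCC[C@@H](C)CCC[C@@H](C)CO | intermediate
15 | (2R,6S)-2,6,10-trimethylundec-9-en-1-yl 4-methylbenzenesulfonate | CC(C)=CCC[C@@H](C)CCC[C@@H](C)COS(=O)(=O)c1ccc(C)cc1 | intermediate
16 | (4R,8S)-4,8,12-trimethyltridec-11-en-1-yne (fragment 2) | CC(C)=CCC[C@@H](C)CCC[C@@H](C)CC#C | intermediate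
17 | 4-[(tert-butyldimethylsilyl)oxy]-2,8-dimethyl-6-(pivaloyloxy)chromenylium trifluoromethanesulfonate | Cc1cc(O[Si](C)(C)C(C)(C)C)c2cc(OC(=O)C(C)(C)C)cc(C)c2[o+]1.[O-]S(=O)(=O)C(F)(F)F | intermediate (not isolated)
18 | monovalent copper acetylide of 16 (ligand omitted) | CC(C)=CCC[C@@H](C)CCC[C@@H](C)CC#C[Cu] | intermediate (not isolated)
19 | (2S)-4-[(tert-butyldimethylsilyl)oxy]-2,8-dimethyl-2-[(4R,8S)-4,8,12-trimethyltridec-11-en-1-yn-1-yl]-2H-chromen-6-yl pivalate | CC(C)=CCC[C@@H](C)CCC[C@@H](C)CC#C[C@]1(C)C=C(O[Si](C)(C)C(C)(C)C)c2cc(OC(=O)C(C)(C)C)cc(C)c2O1 | intermediate (not isolated)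
20 | (2S)-2,8-dimethyl-4-oxo-2-[(4R,8S)-4,8,12-trimethyltridec-11-en-1-yn-1-yl]chroman-6-yl pivalate | CC(C)=CCC[C@@H](C)CCC[C@@H](C)CC#C[C@]1(C)CC(=O)c2cc(OC(=O)C(C)(C)C)cc(C)c2O1 | intermediate
21 | (2R)-2,8-dimethyl-4-oxo-2-[(4R,8S)-4,8,12-trimethyltridec-11-en-1-yl]chroman-6-yl pivalate | CC(C)=CCC[C@@H](C)CCC[C@@H](C)CCC[C@]1(C)CC(=O)c2cc(OC(=O)C(C)(C)C)cc(C)c2O1 | intermediate
22 | (2R)-2,8-dimethyl-2-[(4R,8S)-4,8,12-trimethyltridec-11-en-1-yl]chroman-6-ol | CC(C)=CCC[C@@H](C)CCC[C@@H](C)CCC[C@]1(C)CCc2cc(O)cc(C)c2O1 | target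

Total step count: 10. Longest linear sequence: 7 steps (9 → 10 → 14 → 15 → 16 → 20 → 21 → 22); the chromone branch (1 → 4 → 7 → 8) has 3 steps before the union.

Steps most likely to fail

Step 8 (Proposed new method). The cation may be lost by deprotonation of its C2 methyl group followed by self-condensation, addition to the substituted C2 may be slow, or the ligand may discriminate poorly between the two faces. The fallback uses known chemistry, sets out from tosylate 15 and acetophenone 4, and comes back to the route at 22. Tosylate 15 would be coupled (Li2CuCl4 cat., THF, −20 °C to rt) with the Grignard reagent of commercial 2-(2-bromoethyl)-2-methyl-1,3-dioxolane to give 2-methyl-2-[(4R,8S)-4,8,12-trimethyltridec-11-en-1-yl]-1,3-dioxolane F1. Pyridinium 4-methylbenzenesulfonate in aqueous acetone would then free (6R,10S)-6,10,14-trimethylpentadec-13-en-2-one F2. Kabbe condensation of F2 with 4 (pyrrolidine, PhMe, reflux, water separator) closes ring B by aldol condensation and oxa-Michael addition and should give 6-methoxy-2,8-dimethyl-2-[(4R,8S)-4,8,12-trimethyltridec-11-en-1-yl]chroman-4-one F3 as both C2 epimers. LiAlH4/AlCl3 in Et2O removes the C4 oxygen to give 6-methoxy-2,8-dimethyl-2-[(4R,8S)-4,8,12-trimethyltridec-11-en-1-yl]chromane F4, again as both C2 epimers. Preparative HPLC on a cellulose tris(3,5-dimethylphenylcarbamate) phase would separate the (2R)-methyl ether F5 from the (2S)-methyl ether F6. NaSEt in DMF at 130 °C demethylates F5 to 22 without touching the alkene. In this fallback C2 is set by separation and not by a reaction.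

Step 9. Hydrogenation may stall at the hindered cis-alkene next to the quaternary C2, or may start to saturate C11'=C12' before the alkyne is fully reduced. The fallback masks the alkene, sets out from 20 and returns at 21. mCPBA (1.05 equiv), NaHCO3, CH2Cl2, 0 °C should epoxidise only the electron-rich trisubstituted alkene and give (2S)-2-[(4R,8S)-10-(3,3-dimethyloxiran-2-yl)-4,8-dimethyldec-1-yn-1-yl]-2,8-dimethyl-4-oxochroman-6-yl pivalate F7, as both epoxide epimers; no alkene geometry is at stake because C12' carries two methyl groups. H2, Pd/C, EtOAc then saturates the alkyne with no alkene left to compete and gives (2R)-2-[(4R,8S)-10-(3,3-dimethyloxiran-2-yl)-4,8-dimethyldecyl]-2,8-dimethyl-4-oxochroman-6-yl pivalate F8. NaI, Zn, NaOAc, AcOH restores the alkene through the iodohydrin and reductive elimination, giving 21.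

Step 10. The C4 cation may lose a C3 proton to give the 2H-chromene instead of taking up hydride, or reduction may stop at the chroman-4-ol. The fallback avoids the cation, sets out from 21 and returns at 22. TsNHNH2, EtOH, 60 °C gives (2R)-2,8-dimethyl-4-[2-(4-methylbenzenesulfonyl)hydrazinylidene]-2-[(4R,8S)-4,8,12-trimethyltridec-11-en-1-yl]chroman-6-yl pivalate F9. Catecholborane, CHCl3, 0 °C, then NaOAc·3H2O at reflux, reduces the C=N bond and expels sulfinate and nitrogen to give (2R)-2,8-dimethyl-2-[(4R,8S)-4,8,12-trimethyltridec-11-en-1-yl]chroman-6-yl pivalate F10. LiAlH4, THF, 0 °C cleaves the pivalate to 22.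

Further compounds
F1 | step 8 | 2-methyl-2-[(4R,8S)-4,8,12-trimethyltridec-11-en-1-yl]-1,3-dioxolane | CC(C)=CCC[C@@H](C)CCC[C@@H](C)CCCC1(C)OCCO1
F2 | step 8 | (6R,10S)-6,10,14-trimethylpentadec-13-en-2-one | CC(C)=CCC[C@@H](C)CCC[C@@H](C)CCCC(C)=O
F3 | step 8 | 6-methoxy-2,8-dimethyl-2-[(4R,8S)-4,8,12-trimethyltridec-11-en-1-yl]chroman-4-one (both C2 epimers) | CC(C)=CCC[C@@H](C)CCC[C@@H](C)CCCC1(C)CC(=O)c2cc(OC)cc(C)c2O1
F4 | step 8 | 6-methoxy-2,8-dimethyl-2-[(4R,8S)-4,8,12-trimethyltridec-11-en-1-yl]chromane (both C2 epimers) | CC(C)=CCC[C@@H](C)CCC[C@@H](C)CCCC1(C)CCc2cc(OC)cc(C)c2O1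
F5 | step 8 | (2R)-6-methoxy-2,8-dimethyl-2-[(4R,8S)-4,8,12-trimethyltridec-11-en-1-yl]chromane | CC(C)=CCC[C@@H](C)CCC[C@@H](C)CCC[C@]1(C)CCc2cc(OC)cc(C)c2O1
F6 | step 8 | (2S)-6-methoxy-2,8-dimethyl-2-[(4R,8S)-4,8,12-trimethyltridec-11-en-1-yl]chromane | CC(C)=CCC[C@@H](C)CCC[C@@H](C)CCC[C@@]1(C)CCc2cc(OC)cc(C)c2O1
F7 | step 9 | (2S)-2-[(4R,8S)-10-(3,3-dimethyloxiran-2-yl)-4,8-dimethyldec-1-yn-1-yl]-2,8-dimethyl-4-oxochroman-6-yl pivalate (both epoxide epimers) | CC1(C)OC1CC[C@@H](C)CCC[C@@H](C)CC#C[C@]2(C)CC(=O)c3cc(OC(=O)C(C)(C)C)cc(C)c3O2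
F8 | step 9 | (2R)-2-[(4R,8S)-10-(3,3-dimethyloxiran-2-yl)-4,8-dimethyldecyl]-2,8-dimethyl-4-oxochroman-6-yl pivalate (both epoxide epimers) | CC1(C)OC1CC[C@@H](C)CCC[C@@H](C)CCC[C@]2(C)CC(=O)c3cc(OC(=O)C(C)(C)C)cc(C)c3O2
F9 | step 10 | (2R)-2,8-dimethyl-4-[2-(4-methylbenzenesulfonyl)hydrazinylidene]-2-[(4R,8S)-4,8,12-trimethyltridec-11-en-1-yl]chroman-6-yl pivalate | CC(C)=CCC[C@@H](C)CCC[C@@H](C)CCC[C@]1(C)CC(=NNS(=O)(=O)c2ccc(C)cc2)c3cc(OC(=O)C(C)(C)C)cc(C)c3O1
F10 | step 10 | (2R)-2,8-dimethyl-2-[(4R,8S)-4,8,12-trimethyltridec-11-en-1-yl]chroman-6-yl pivalate | CC(C)=CCC[C@@H](C)CCC[C@@H](C)CCC[C@]1(C)CCc2cc(OC(=O)C(C)(C)C)cc(C)c2O1
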